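If you want the end of oak, count how many half-lives of the single product fit into its time. The starting material takes up reagent once to give single product, and the single product takes it up again to give bis adduct.

the same everywhere: starting material 0.50 M

| run | reagent | remark | time |
|---|---|---|---|
| spring | 0.45 equiv | run made earlier |  |
| summer | 3.6 equiv | run made earlier |  |
| ash | 0.800 equiv |  | 10 d |
| oak | 4.00 equiv |  | 10 d |
| birch | 1.50 equiv |  | 10 d |

| run | time / d | bis adduct / % | starting material / % |
|---|---|---|---|
| spring | 1.25 | 1 | 69 |
| spring | 3.00 | 6 | 53 |
| spring | 4.00 | 5 | 45 |
| spring | 6.00 | 6 | 37 |
| spring | 8.00 | 3 | 35 |
| spring | 10.0 | 2 | 31 |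
| summer | 0.500 | 18 | 21 |
| summer | 1.67 | 58 | 1 |
| summer | 3.00 | 78 | 0 |
| summer | 4.00 | 83 | 0 |
| summer | 6.00 | 90 | 1 |
| summer | 8.00 | 93 | 0 |
| summer | 10.0 | 93 | 1 |

(readings scatter by 1.5 percentage points)

- which of these holds the largest part of the starting material at the end of ash (single product / bis adduct / starting material)
- which of these holds the largest part of the starting material at the end of oak (single product / bis adduct / starting material)
- which of these holds the largest part of the starting material at the end of birch (single product / bis adduct / starting material)
- how much bis adduct is there at the end of oak, in percent of the starting material charged



Summer shows the second addition by itself, since its starting material reads 1 % after 1.67 d. I read the gap under its plateau of 93 % as single product still to cross. That gap shrinks from 35 percentage points to 10 points by 4.00 d, a pseudo-first-order loss of 0.538 d⁻¹. For the free reagent, take the charge less one reagent per starting material and one more per bis adduct at 3.00 d, which leaves about 0.945 M. Dividing gives the clearing constant, the loss of single product per molar of free reagent: 0.569 M⁻¹ d⁻¹, a reading with the scatter in it. The half-life is then ln(2) over this constant times the free reagent.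

My reckoning for oak takes the free reagent late in the run as the charge less two per plateau bis adduct, 1.07 M. That gives a half-life of 1.14 d, so 8.78 half-lives fit, and these would leave 0.227 % of a full charge of single product. I therefore expect bis adduct to lead oak at summer's plateau, 93 %. Birch, after one addition per starting material, has 0.250 M of free reagent, enough for half of its single product, so on this count birch comes to a tie between single product and bis adduct, and I leave its leader open. Ash charges 0.800 equiv, under one reagent per starting material, so I give it no count and put single product first.

The forecast names single product for ash, bis adduct for oak and bis adduct for birch, with 94 % bis adduct in oak: “slightly more reagent than summer, so the plateau is about 94%”. Its oak figure stands above my plateau.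

The flasks give single product in ash, bis adduct in oak and bis adduct in birch, with 93.4 % bis adduct in oak.

    crystals ⇌ by-product, rate k1*(cs1 - [by-product]) while solid is left; crystals form when [by-product] > cs1 (solubility = 22.0 mM, k = 6.30 h⁻¹)
    starting material + reagent → single product + by-product (k = 0.0790 M⁻¹ h⁻¹)
    starting material + single product → side product (k = 0.0240 M⁻¹ h⁻¹)
    reagent + single product → bis adduct + by-product (k = 0.0270 M⁻¹ h⁻¹)

At the end of oak, 52.5 % of the reagent charge is free, which gives 8.61 half-lives at that level, and single product stands at 0.0901 %. So the missing 6.60 % is not unfinished single product but side product, 6.51 %: oak without the loss of starting material + single product to side product gives 99.9 % bis adduct against 93.4 %. Birch, with 18.8 % of its reagent free after 5.00 d, gets 0.580 half-lives from there if that level held, and it ends with 28.0 % single product.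

The numbers in the tables are calculated for an exercise.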